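## The problem

The target 20 is a carotane (daucane) sesquiterpenoid ester: a trans-fused bicyclo[5.3.0]decane in which a cyclopentane (C1–C5) and a cycloheptane (C1, C5–C10) share the C1–C5 bond, with C1 the methyl-bearing fusion carbon, C4 the isopropyl carbinol, C5 the fusion CH, C6 the carbinol that carries the 4-hydroxybenzoate, C8 the methyl carbinol and C9 the secondary carbinol. Six stereocentres (1R,4R,5S,6S,8S,9S) must be set, among them an all-carbon quaternary centre at C1 and tertiary alcohols at C4 and C8. On the five-membered ring the C1 methyl and the C4 hydroxyl are cis (1,3) and both trans to H5; on the seven-membered ring the C6 and C9 oxygens lie on the face of H5 and the C8 hydroxyl on the opposite face. Only C4 can be bought: it can pass its configuration to C1 if something attached to its oxygen is made to reach C1, and the rigid bicycle formed in that way then governs C5 and C6. C9 is 1,6-related to C4 in any open-chain precursor and so needs reagent control, after which it is the natural director for its neighbour C8. The fragile points are the β-relationship between the C4 hydroxyl and C6 (retro-aldol cleavage or dehydration whenever C6 is a carbonyl and O4 is free), the aryl ester (hydride, alkoxide, hot fluoride) and the free phenol. The feature that opens the key step is the cis-1,3 pair O4/CH3(C1) with C5 between them: if C5 carries C6 as an aldehyde conjugated to a C1=C5 double bond, a one-carbon radical tied through silicon to O4 can bond only to C1 and only on the oxygen's face, so removing the tether leaves exactly the methyl and hydroxyl of the target.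

## Retrosynthesis

**20 ⇒ 19.** No skeletal bond is cut. The phenol and the C9 hydroxyl are released together by hydrogenolysis of a benzyl ether and a benzyloxymethyl (BOM) ether. With two hydrogenolysable groups the last step sheds only small volatile fragments, and the ester travels as its robust 4-(benzyloxy)benzoate. The forward step needs a substrate without alkenes, which holds once C8 is hydrated.

**19 ⇒ 18.** The C8–O bond is cut: the tertiary carbinol is taken back to an exocyclic methylene. Adding a methyl nucleophile to a C8 ketone would tend to put the new hydroxyl cis to the C9 oxygen, and an 8,9-epoxide would need an endocyclic alkene that the ring closure below does not deliver. The exocyclic alkene is what that closure leaves, and the C9 substituent is next door to send oxygen to the opposite face. Asked of the forward reaction: Markovnikov hydration, anti to the C9 substituent.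

**18 ⇒ 16 + 17.** The ester C–O bond is cut, giving diol 16 and 4-(benzyloxy)benzoyl chloride 17. Acylating late keeps the ester away from the aluminium and fluoride steps. It is selective because C9 is still protected and C4 is tertiary, so C6–OH is the only acylable hydroxyl.

**16 ⇒ 15.** The C1 methyl and the C4 hydroxyl are read as the two ends of an O–SiMe2–CH2 bridge. This retron carries the plan: a cis-1,3 hydroxy/methyl pair on a cyclopentane is the trace of a cleaved silicon tether. The forward step must cleave one Si–O and one Si–C bond of siloxane 15 without touching the BOM ether or the exocyclic alkene.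

**15 ⇒ 14.** The C6–C7 bond is cut, opening the seven-membered ring to aldehyde 14 with an isopropenyl terminus (type 2 carbonyl-ene retron: homoallylic alcohol with exocyclic methylene). Closing at C8–C9 or C9–C10 would need two functionalised ends. The C6–C7 cut reuses the aldehyde that activates the radical acceptor together with an unfunctionalised alkene, and it leaves the C6 hydroxyl and the C8 methylene, both needed later. The forward reaction must set C6 through the ring-forming transition state on a hindered aldehyde.

**14 ⇒ 13.** The bond between C1 and the future methyl carbon is cut, opening the oxasilacycle to the (bromomethyl)dimethylsilyl ether 13 of a cyclopentene carbaldehyde. C1 and C5 flatten into an enal and C4 becomes the only ring stereocentre. A methyl cuprate addition to the same enal would depend on facial discrimination between isopropyl and silyloxy at a tetrasubstituted acceptor; the tether removes that question. Asked: 6-endo regiochemistry and hydrogen delivery at C5 trans to the new bond.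

**13 ⇒ 11 + 12; 11 ⇒ 10.** Functional-group steps only: the labile bromomethylsilyl ether is installed from tertiary alcohol 11 and silane 12 just before use, and a triethylsilyl (TES) ether (10) protects O4 through the earlier steps.

**10 ⇒ 9 (⇒ 8 ⇒ 7).** The C1=C5 bond is cut: a 2-substituted cyclopent-1-ene-1-carbaldehyde is the aldol condensation product of a 1,6-keto aldehyde (9). This removes the ring and returns an open chain whose two carbonyls come from one alkene. Asked: the aldehyde α-carbon, not a ketone α-carbon, must be the nucleophile. Compounds 8 and 7 differ from 9 only in acetal and BOM protection.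

**7 ⇒ 4 + 5.** The C9–C10 bond is cut: aldol of methyl ketone 4, through its boron enolate 6, with methacrolein 5. One step brings in C7, C8, its methyl and C9 with the C9 oxygen and the ene alkene in place. Alkylation with a methallyl electrophile would leave C9 unoxidised. Asked: enolisation on the methyl side and reagent-controlled attack on one aldehyde face.

**4 ⇒ 2 ⇒ 1.** Reconnecting the ketone and acetal carbons (through keto aldehyde 3) gives the trisubstituted alkene of (S)-terpinen-4-ol 1, carried as its TES ether 2. Compound 1 supplies ten of the fifteen skeletal carbons and the C4 stereocentre with oxygen and isopropyl in place; its ring methyl becomes C10.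

## Roads not taken

**Alternative 1:** Three-component conjugate addition–aldol. The cuts are C1–CH3 and C5–C6. The acceptor is enone A1, 3-(1,3-dioxolan-2-ylmethyl)cyclopent-2-en-1-one, and the electrophile is aldehyde A2, (2-methyl-1,3-dioxolan-2-yl)acetaldehyde. AlMe3 under Cu(OTf)2 and a chiral phosphoramidite ligand would add methyl to A1, and the aluminium enolate would be trapped by A2 to give aldol A3 with C1, C5 and C6 set and no ring closed. Its merits are real: catalytic asymmetric entry, two C–C bonds and three stereocentres in one flask, and both seven-ring termini already oxidised, so a reductive carbonyl coupling could close C8–C9 with both oxygens in place. In convergence and in avoiding stoichiometric tin it is better than the chosen plan. Its weak points for this target are: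
- five-membered enones such as A1 are the less selective substrates for this quaternary-centre chemistry;
- the C6 configuration rests on an aluminium enolate aldol with A2 of uncertain sense;
- the isopropyl group must later be added to a hindered, enolisable C4 ketone on the correct face;
- a reductive pinacol closure usually favours the cis diol, whereas 20 is trans at C8/C9.

The chosen plan sets against this that its absolute configuration comes from the chiral pool, that C4 is complete from the start, and that C1 follows from a geometric necessity, not from a catalyst-controlled selectivity.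

**Alternative 2:** Ring contraction as the strategic step. The cut is C1=C5: amine–acid-catalysed aldol condensation of keto aldehyde 3 to 5-isopropyl-2-methyl-5-(triethylsilyloxy)cyclopent-1-ene-1-carbaldehyde A4. This step is more reliable than the key step here, fully precedented and only two operations from 1; the chosen plan uses the same condensation as step 6. As a centrepiece it forms the easiest bond and no stereocentre. From A4 the quaternary C1 must still be built on a tetrasubstituted enal, and either the ring methyl must be functionalised at the γ-position to become C10 or the whole C10–C7 chain delivered as a nucleophile, with face selection between isopropyl and silyloxy unsecured. The chosen plan keeps the condensation but attaches the chain earlier, at the methyl ketone where regioselective enolisation is simple, and adds the tether to solve C1.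

Key step: step 9

Assumption 1: (S)-(+)-terpinen-4-ol is taken as purchasable in high enantiomeric purity; lower-grade material would be upgraded through a crystalline ester before use.
Assumption 2: (+)-Ipc2BCl (from (−)-α-pinene) is taken to direct a methyl-ketone enolate to the Si face of methacrolein, giving (S) at C9; if the sense is opposite on this substrate the antipodal reagent is used.

## Route

Step 1
Reactants: 1 (S)-(+)-terpinen-4-ol
Product: 2 triethyl{[(1S)-4-methyl-1-(propan-2-yl)cyclohex-3-en-1-yl]oxy}silane
Conditions: TESOTf, 2,6-lutidine, CH2Cl2, 0 °C → rt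
Reagents that add atoms: triethylsilyl trifluoromethanesulfonate, CC[Si](CC)(CC)OS(=O)(=O)C(F)(F)F
Why: Silyl triflate silylation of a hindered tertiary alcohol; it masks O4 so the carbonyls released in step 2 cannot form cyclic hemiketals and the boron and amine reagents meet no free hydroxyl; no stereocentre is touched.

Step 2
Reactants: 2 triethyl{[(1S)-4-methyl-1-(propan-2-yl)cyclohex-3-en-1-yl]oxy}silane
Product: 4 (5S)-7,7-dimethoxy-5-(propan-2-yl)-5-(triethylsilyloxy)heptan-2-one, via keto aldehyde 3 (not isolated)
Conditions: O3, CH2Cl2/MeOH, −78 °C; Me2S, −78 °C → rt; then HC(OMe)3, PPTS (cat.), rt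
Reagents that add atoms: ozone, [O-][O+]=O; trimethyl orthoformate, COC(OC)OC; methanol, CO
Why: Ozonolysis with reductive work-up cleaves the only C=C to a methyl ketone and an aldehyde; under weak acid with orthoformate only the aldehyde is converted into its dimethyl acetal, conditions a tertiary TES ether tolerates, so the two carbonyls are differentiated in one flask.

Step 3
Reactants: 4 (5S)-7,7-dimethoxy-5-(propan-2-yl)-5-(triethylsilyloxy)heptan-2-one; 5 methacrolein
Product: 7 (3S,8S)-3-hydroxy-10,10-dimethoxy-2-methyl-8-(propan-2-yl)-8-(triethylsilyloxy)dec-1-en-5-one, via enol diisopinocampheylborinate 6 (not isolated)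
Conditions: (+)-Ipc2BCl, Et3N, Et2O, 0 °C; 5, −78 → −20 °C; H2O2, MeOH, pH 7 buffer
Reagents that add atoms: none
Why: Boron-mediated aldol of a methyl ketone: the bulky chloroborane with Et3N enolises on the methyl side and the isopinocampheyl ligands select one face of methacrolein in the cyclic transition state, setting C9 as (S) in the sense stated in assumption 2; C4 is too remote to help or hinder, so this is reagent control only and some C9 epimer is expected, to be removed by chromatography here or at the rigid tricycle 15.

Step 4
Reactants: 7 (3S,8S)-3-hydroxy-10,10-dimethoxy-2-methyl-8-(propan-2-yl)-8-(triethylsilyloxy)dec-1-en-5-one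
Product: 8 (3S,8S)-3-[(benzyloxy)methoxy]-10,10-dimethoxy-2-methyl-8-(propan-2-yl)-8-(triethylsilyloxy)dec-1-en-5-one
Conditions: BOMCl, iPr2NEt, Bu4NI (cat.), CH2Cl2, 0 °C → rt
Reagents that add atoms: benzyl chloromethyl ether, ClCOCc1ccccc1
Why: Alkylation of the secondary allylic alcohol under amine base, mild enough for a β-hydroxy ketone; the BOM acetal resists fluoride, tin hydride and base, can be kept while the TES ether is removed, and leaves in the final hydrogenolysis.

Step 5
Reactants: 8 (3S,8S)-3-[(benzyloxy)methoxy]-10,10-dimethoxy-2-methyl-8-(propan-2-yl)-8-(triethylsilyloxy)dec-1-en-5-one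
Product: 9 (3S,8S)-8-[(benzyloxy)methoxy]-9-methyl-6-oxo-3-(propan-2-yl)-3-(triethylsilyloxy)dec-9-enal
Conditions: 10% aq. oxalic acid on SiO2, CH2Cl2, rt
Reagents that add atoms: water, O
Why: Acetal hydrolysis on wet acidic silica; a dimethyl acetal of an aldehyde cleaves under conditions that leave a formaldehyde acetal (BOM) and a tertiary TES ether intact.

Step 6
Reactants: 9 (3S,8S)-8-[(benzyloxy)methoxy]-9-methyl-6-oxo-3-(propan-2-yl)-3-(triethylsilyloxy)dec-9-enal
Product: 10 (5R)-2-{(2S)-2-[(benzyloxy)methoxy]-3-methylbut-3-en-1-yl}-5-(propan-2-yl)-5-(triethylsilyloxy)cyclopent-1-ene-1-carbaldehyde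
Conditions: piperidine, AcOH, benzene, rt
Reagents that add atoms: none
Why: Amine-catalysed intramolecular aldol condensation (the classical ring contraction of a cyclohexene ozonolysis product): the aldehyde forms its enamine far faster than the ketone, C5 attacks the C1 ketone in a five-ring closure and water is lost to the conjugated tetrasubstituted enal; the buffered medium limits β-elimination of the C4 silyloxy and C9 alkoxy groups.

Step 7
Reactants: 10 (5R)-2-{(2S)-2-[(benzyloxy)methoxy]-3-methylbut-3-en-1-yl}-5-(propan-2-yl)-5-(triethylsilyloxy)cyclopent-1-ene-1-carbaldehyde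
Product: 11 (5R)-2-{(2S)-2-[(benzyloxy)methoxy]-3-methylbut-3-en-1-yl}-5-hydroxy-5-(propan-2-yl)cyclopent-1-ene-1-carbaldehyde
Conditions: HF·pyridine, pyridine, THF, 0 °C → rt
Reagents that add atoms: none
Why: Buffered fluoride cleavage of the TES ether; the BOM acetal is inert and the enal is kept away from basic fluoride, which could trigger vinylogous elimination of the C9 alkoxy group.

Step 8
Reactants: 11 (5R)-2-{(2S)-2-[(benzyloxy)methoxy]-3-methylbut-3-en-1-yl}-5-hydroxy-5-(propan-2-yl)cyclopent-1-ene-1-carbaldehyde; 12 (bromomethyl)chlorodimethylsilane
Product: 13 (5R)-2-{(2S)-2-[(benzyloxy)methoxy]-3-methylbut-3-en-1-yl}-5-{[(bromomethyl)dimethylsilyl]oxy}-5-(propan-2-yl)cyclopent-1-ene-1-carbaldehyde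
Conditions: Et3N, DMAP (cat.), CH2Cl2, 0 °C → rt; used without chromatography
Reagents that add atoms: none
Why: Silylation of the tertiary alcohol with a chlorosilane no larger than Me3SiCl; the ether is hydrolytically labile, so it is made last and used directly.

Step 9
Reactants: 13 (5R)-2-{(2S)-2-[(benzyloxy)methoxy]-3-methylbut-3-en-1-yl}-5-{[(bromomethyl)dimethylsilyl]oxy}-5-(propan-2-yl)cyclopent-1-ene-1-carbaldehyde
Product: 14 5-{(2S)-2-[(benzyloxy)methoxy]-3-methylbut-3-en-1-yl}-3,3-dimethyl-1-(propan-2-yl)-2-oxa-3-silabicyclo[3.2.1]octane-8-carbaldehyde (formyl group syn to the O–Si–CH2 bridge)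
Conditions: Bu3SnH (syringe pump), AIBN (cat.), benzene, 80 °C, high dilution
Reagents that add atoms: none
Why: The tin radical abstracts bromine, the nucleophilic α-silylmethyl radical held on O4 adds to the enal β-carbon C1, and the α-formyl radical at C5 is reduced by Bu3SnH. The closest known reaction type is the reductive radical cyclisation of (bromomethyl)dimethylsilyl ethers of allylic alcohols, including 6-endo closures onto conjugated acceptors whose tether sits on the α-substituent; here the same reaction is applied to a cyclic enal with a fully substituted β-carbon. One ring closes, a 1-oxa-2-silacyclohexane formed by 6-endo-trig attack, which bridges C4 and C1 as a 2-oxa-3-silabicyclo[3.2.1]octane. The 6-endo mode is needed over 5-exo, and polarity and sterics both secure it: 5-exo attack at C5 would place a nucleophilic radical on the electron-poor α-carbon, build a quaternary centre beside C4 and leave an unstabilised radical. C1 is controlled by the tether, which can span the ring only on the face of O4, so the new carbon is cis to the C4 oxygen by necessity. C5 is set in the hydrogen transfer: in the chair oxasilacyclohexane the axial hydrogen of the Si–CH2 carbon and the ring oxygen are syn-axial to C5 and screen the face over the O–Si–CH2 bridge, as the axial hydrogens do in bicyclo[3.2.1]octan-8-yl systems, so Bu3SnH should approach over the two-carbon bridge; the formyl group then ends syn to the O–Si–CH2 bridge and trans to C10 as 20 requires, and this facial preference is the least secure element of the step. Cyclisation must also outrun direct reduction of the first radical, which slow stannane addition at high dilution favours, while the C5 radical must be reduced before it adds to the isopropenyl group, which is expected because either mode of that addition would make C5 the centre of three contiguous fully substituted carbons.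

Step 10
Reactants: 14 5-{(2S)-2-[(benzyloxy)methoxy]-3-methylbut-3-en-1-yl}-3,3-dimethyl-1-(propan-2-yl)-2-oxa-3-silabicyclo[3.2.1]octane-8-carbaldehyde
Product: 15 siloxane-bridged hydroazulenol (skeleton of 16 with O4 and the C1 methylene still joined through SiMe2; free C6–OH, C9–OBOM, C8 exocyclic methylene)
Conditions: Me2AlCl (2–3 equiv), CH2Cl2, −78 → 0 °C
Reagents that add atoms: none
Why: Lewis acid-promoted type 2 carbonyl-ene cyclisation: the terminal carbon C7 of the 1,1-disubstituted alkene attacks the aluminium-bound aldehyde and a methyl hydrogen passes to oxygen, closing the seven-membered ring with an exocyclic methylene at C8; the aluminium-bound oxygen should turn outward, away from the oxasilacyclohexane over which the formyl group sits, while C7 reaches the carbonyl carbon from the C1 side, which places H6 anti to H5 and gives the (S) carbinol at C6; Me2AlCl takes up the proton of the new alcohol as methane.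

Step 11
Reactants: 15 siloxane-bridged hydroazulenol
Product: 16 (3R,3aS,4S,7S,8aR)-7-[(benzyloxy)methoxy]-8a-methyl-6-methylidene-3-(propan-2-yl)decahydroazulene-3,4-diol
Conditions: TBAF (excess, hydrate), DMF, 75 °C
Reagents that add atoms: none
Why: Fluoride-induced protodesilylation of a cyclic alkoxysilane: fluoride opens the Si–O bond, and the pentacoordinate silicon, assisted by the neighbouring alkoxide, gives up its carbon, which is protonated by water; the bridge becomes the C1 methyl and the free C4 hydroxyl, no stereocentre changes and the BOM ether is stable.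

Step 12
Reactants: 16 (3R,3aS,4S,7S,8aR)-7-[(benzyloxy)methoxy]-8a-methyl-6-methylidene-3-(propan-2-yl)decahydroazulene-3,4-diol; 17 4-(benzyloxy)benzoyl chloride
Product: 18 (3R,3aS,4S,7S,8aR)-7-[(benzyloxy)methoxy]-3-hydroxy-8a-methyl-6-methylidene-3-(propan-2-yl)decahydroazulen-4-yl 4-(benzyloxy)benzoate
Conditions: Et3N, DMAP, CH2Cl2, 0 °C → rt
Reagents that add atoms: none
Why: DMAP-catalysed acylation; only the secondary C6 hydroxyl reacts, since the C4 hydroxyl is tertiary and C9 is still protected.

Step 13
Reactants: 18 (3R,3aS,4S,7S,8aR)-7-[(benzyloxy)methoxy]-3-hydroxy-8a-methyl-6-methylidene-3-(propan-2-yl)decahydroazulen-4-yl 4-(benzyloxy)benzoate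
Product: 19 (3R,3aS,4S,6S,7S,8aR)-7-[(benzyloxy)methoxy]-3,6-dihydroxy-6,8a-dimethyl-3-(propan-2-yl)decahydroazulen-4-yl 4-(benzyloxy)benzoate
Conditions: Mn(dpm)3 (cat.), PhSiH3, O2 (1 atm), i-PrOH/CH2Cl2, 0 °C → rt
Reagents that add atoms: dioxygen, O=O
Why: Mukaiyama hydration: metal hydride hydrogen-atom transfer to the 1,1-disubstituted alkene, capture of the tertiary C8 radical by O2 and reduction of the peroxide in situ give the Markovnikov tertiary alcohol; oxygen is expected to bond anti to the adjacent C9 benzyloxymethoxy group and away from the C6 ester (1,2-induction in a cyclic radical), which gives the trans C8/C9 arrangement, C8 (S).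

Step 14
Reactants: 19 (3R,3aS,4S,6S,7S,8aR)-7-[(benzyloxy)methoxy]-3,6-dihydroxy-6,8a-dimethyl-3-(propan-2-yl)decahydroazulen-4-yl 4-(benzyloxy)benzoate
Product: 20 (3R,3aS,4S,6S,7S,8aR)-3,6,7-trihydroxy-6,8a-dimethyl-3-(propan-2-yl)decahydroazulen-4-yl 4-hydroxybenzoate
Conditions: H2 (1 atm), Pd(OH)2/C, EtOAc/MeOH, rt
Reagents that add atoms: none
Why: Hydrogenolysis removes the aryl benzyl ether and the BOM group (the residual hemiacetal loses formaldehyde) in one operation; no alkene, epimerisable centre or hydrogenolysable ester is present.

## Compound list

1 | (S)-(+)-terpinen-4-ol, (1S)-4-methyl-1-(propan-2-yl)cyclohex-3-en-1-ol | CC(C)[C@]1(O)CCC(C)=CC1 | starting material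
2 | triethyl{[(1S)-4-methyl-1-(propan-2-yl)cyclohex-3-en-1-yl]oxy}silane | CC(C)[C@]1(O[Si](CC)(CC)CC)CCC(C)=CC1 | intermediate
3 | (3S)-6-oxo-3-(propan-2-yl)-3-(triethylsilyloxy)heptanal (formed in the flask) | CC(C)[C@](CC=O)(O[Si](CC)(CC)CC)CCC(C)=O | intermediate
4 | (5S)-7,7-dimethoxy-5-(propan-2-yl)-5-(triethylsilyloxy)heptan-2-one | CC(C)[C@](CC(OC)OC)(O[Si](CC)(CC)CC)CCC(C)=O | intermediate
5 | methacrolein (2-methylprop-2-enal) | CC(=C)C=O | starting material
6 | enol diisopinocampheylborinate of 4 (boron enolate on the methyl side, isopinocampheyl groups from (−)-α-pinene; formed in the flask) | CC(C)[C@](CC(OC)OC)(O[Si](CC)(CC)CC)CCC(=C)OB([C@H]1C[C@H]2C[C@@H]([C@@H]1C)C2(C)C)[C@H]1C[C@H]2C[C@@H]([C@@H]1C)C2(C)C | intermediate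
7 | (3S,8S)-3-hydroxy-10,10-dimethoxy-2-methyl-8-(propan-2-yl)-8-(triethylsilyloxy)dec-1-en-5-one | CC(C)[C@](CC(OC)OC)(O[Si](CC)(CC)CC)CCC(=O)C[C@H](O)C(C)=C | intermediate
8 | (3S,8S)-3-[(benzyloxy)methoxy]-10,10-dimethoxy-2-methyl-8-(propan-2-yl)-8-(triethylsilyloxy)dec-1-en-5-one | CC(C)[C@](CC(OC)OC)(O[Si](CC)(CC)CC)CCC(=O)C[C@H](OCOCc1ccccc1)C(C)=C | intermediate
9 | (3S,8S)-8-[(benzyloxy)methoxy]-9-methyl-6-oxo-3-(propan-2-yl)-3-(triethylsilyloxy)dec-9-enal | CC(C)[C@](CC=O)(O[Si](CC)(CC)CC)CCC(=O)C[C@H](OCOCc1ccccc1)C(C)=C | intermediate
10 | (5R)-2-{(2S)-2-[(benzyloxy)methoxy]-3-methylbut-3-en-1-yl}-5-(propan-2-yl)-5-(triethylsilyloxy)cyclopent-1-ene-1-carbaldehyde | CC(C)[C@]1(O[Si](CC)(CC)CC)CCC(C[C@H](OCOCc2ccccc2)C(C)=C)=C1C=O | intermediate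
11 | (5R)-2-{(2S)-2-[(benzyloxy)methoxy]-3-methylbut-3-en-1-yl}-5-hydroxy-5-(propan-2-yl)cyclopent-1-ene-1-carbaldehyde | CC(C)[C@]1(O)CCC(C[C@H](OCOCc2ccccc2)C(C)=C)=C1C=O | intermediate
12 | (bromomethyl)chlorodimethylsilane | C[Si](C)(Cl)CBr | starting material
13 | (5R)-2-{(2S)-2-[(benzyloxy)methoxy]-3-methylbut-3-en-1-yl}-5-{[(bromomethyl)dimethylsilyl]oxy}-5-(propan-2-yl)cyclopent-1-ene-1-carbaldehyde | CC(C)[C@]1(O[Si](C)(C)CBr)CCC(C[C@H](OCOCc2ccccc2)C(C)=C)=C1C=O | intermediate
14 | 5-{(2S)-2-[(benzyloxy)methoxy]-3-methylbut-3-en-1-yl}-3,3-dimethyl-1-(propan-2-yl)-2-oxa-3-silabicyclo[3.2.1]octane-8-carbaldehyde, formyl group on the one-carbon bridge syn to the O–Si–CH2 bridge; C1, C4, C5 as in the target | CC(C)[C@@]12CC[C@@](C[C@H](OCOCc3ccccc3)C(C)=C)(C[Si](C)(C)O1)[C@H]2C=O | intermediate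
15 | siloxane-bridged hydroazulenol: trans-fused hydroazulene of 16 with O4–SiMe2–CH2–C1 bridge retained, (6S)-hydroxyl, (9S)-benzyloxymethoxy, C8 exocyclic methylene | CC(C)[C@@]12CC[C@]3(C[Si](C)(C)O1)C[C@H](OCOCc4ccccc4)C(=C)C[C@H](O)[C@@H]23 | intermediate
16 | (3R,3aS,4S,7S,8aR)-7-[(benzyloxy)methoxy]-8a-methyl-6-methylidene-3-(propan-2-yl)decahydroazulene-3,4-diol | CC(C)[C@]1(O)CC[C@]2(C)C[C@H](OCOCc3ccccc3)C(=C)C[C@H](O)[C@H]21 | intermediate
17 | 4-(benzyloxy)benzoyl chloride | O=C(Cl)c1ccc(OCc2ccccc2)cc1 | starting material
18 | (3R,3aS,4S,7S,8aR)-7-[(benzyloxy)methoxy]-3-hydroxy-8a-methyl-6-methylidene-3-(propan-2-yl)decahydroazulen-4-yl 4-(benzyloxy)benzoate | CC(C)[C@]1(O)CC[C@]2(C)C[C@H](OCOCc3ccccc3)C(=C)C[C@H](OC(=O)c4ccc(OCc5ccccc5)cc4)[C@H]21 | intermediate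
19 | (3R,3aS,4S,6S,7S,8aR)-7-[(benzyloxy)methoxy]-3,6-dihydroxy-6,8a-dimethyl-3-(propan-2-yl)decahydroazulen-4-yl 4-(benzyloxy)benzoate | CC(C)[C@]1(O)CC[C@]2(C)C[C@H](OCOCc3ccccc3)[C@@](C)(O)C[C@H](OC(=O)c4ccc(OCc5ccccc5)cc4)[C@H]21 | intermediate
20 | (3R,3aS,4S,6S,7S,8aR)-3,6,7-trihydroxy-6,8a-dimethyl-3-(propan-2-yl)decahydroazulen-4-yl 4-hydroxybenzoate (CNP0197754.1) | CC(C)[C@]1(O)CC[C@]2(C)C[C@H](O)[C@@](C)(O)C[C@H](OC(=O)c3ccc(O)cc3)[C@H]21 | target

## Step count and least certain steps

Total: 14 steps. Longest linear sequence: 14 steps (1 → 20); 5, 12 and 17 are used as purchased.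

**Step 9 (key step).** The most likely failure is poor facial selectivity in the hydrogen transfer at C5: only one axial hydrogen and the ring oxygen screen the face over the O–Si–CH2 bridge, so the preference for approach over the two-carbon bridge may be small. A second failure is direct reduction of the first radical before the slow bridged closure.

**Step 11.** The most likely failure is sluggish C–Si cleavage: a six-membered alkoxysilane gains less from pentacoordination than the five-membered rings on which this protodesilylation is best established, and forcing the conditions invites base-induced migration of the exocyclic alkene. The fallback replaces protodesilylation by oxidation and radical deoxygenation. From 15, Tamao–Fleming oxidation (KF, KHCO3, H2O2, THF/MeOH) would give the triol F1. Its primary hydroxyl alone should react with 1,1'-thiocarbonyldiimidazole to give the imidazole-1-carbothioate F2; an acyl-type derivative is chosen because a halide or sulfonate at this carbon could be displaced by the cis C4 hydroxyl to form a bridged ether. Barton–McCombie reduction with Bu3SnH and AIBN in refluxing toluene, at high stannane concentration so that the primary radical is quenched before it can add to the exocyclic alkene, would return to the route at 16.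

**Step 10.** The most likely failure is diversion of a stepwise cationic pathway. After C6–C7 bonding, the developing C8 cation can take a hydride from C9 to form an oxocarbenium ion, or the Lewis acid can ionise the allylic acetal; the allylic oxygen also lowers the nucleophilicity of the alkene. The fallback closes the same bond with an organochromium nucleophile. From 14, ene-type chlorination of the isopropenyl group (Ca(OCl)2, CO2, CH2Cl2/H2O) would give the allylic chloride F3. Intramolecular Nozaki–Hiyama allylation with CrCl2 in THF would return to the route at 15; the C6 configuration from this closure would have to be confirmed.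

**Step 13.** The most likely failure is low facial selectivity in oxygen capture by the tertiary radical of a flexible seven-membered ring. The fallback uses osmylation, which reliably occurs anti to an allylic oxygen. From 18, OsO4/NMO would give the triol F4 (C8 hydroxyl trans to the C9 oxygen, plus a primary hydroxyl). Selective iodination of the primary hydroxyl (I2, PPh3, imidazole, 0 °C) would give the iodide F5. Bu3SnH reduction would return to the route at 19.

**Step 3.** The most likely failure is incomplete reagent control at C9, leaving an epimer that is hard to separate while the two stereocentres are far apart in an open chain. The fallback is an enantioselective Mukaiyama aldol. From 4, LiN(iPr)2 and Me3SiCl would give the trimethylsilyl enol ether F6. Its addition to methacrolein 5 under the oxazaborolidinone prepared from N-tosyl-(S)-valine and BH3·THF, followed by citric acid in methanol, would return to the route at 7.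

## Further compounds

F1 | step 11 | triol: 16 with CH2OH in place of the C1 methyl, all stereocentres arranged in space as in 16 | CC(C)[C@]1(O)CC[C@]2(CO)C[C@H](OCOCc3ccccc3)C(=C)C[C@H](O)[C@H]21
F2 | step 11 | imidazole-1-carbothioate: F1 with its primary hydroxyl converted into CH2OC(=S)(imidazol-1-yl) | CC(C)[C@]1(O)CC[C@]2(COC(=S)n3ccnc3)C[C@H](OCOCc4ccccc4)C(=C)C[C@H](O)[C@H]21
F3 | step 10 | allylic chloride: 14 with the isopropenyl group converted into 3-chloroprop-1-en-2-yl | CC(C)[C@@]12CC[C@@](C[C@H](OCOCc3ccccc3)C(=C)CCl)(C[Si](C)(C)O1)[C@H]2C=O
F4 | step 13 | triol: 19 with CH2OH in place of the C8 methyl | CC(C)[C@]1(O)CC[C@]2(C)C[C@H](OCOCc3ccccc3)[C@@](CO)(O)C[C@H](OC(=O)c4ccc(OCc5ccccc5)cc4)[C@H]21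
F5 | step 13 | iodide: 19 with CH2I in place of the C8 methyl | CC(C)[C@]1(O)CC[C@]2(C)C[C@H](OCOCc3ccccc3)[C@@](CI)(O)C[C@H](OC(=O)c4ccc(OCc5ccccc5)cc4)[C@H]21
F6 | step 3 | trimethylsilyl enol ether of 4 (methyl side) | CC(C)[C@](CC(OC)OC)(O[Si](CC)(CC)CC)CCC(=C)O[Si](C)(C)C
A1 | alternative 1 | 3-(1,3-dioxolan-2-ylmethyl)cyclopent-2-en-1-one | O=C1CCC(CC2OCCO2)=C1
A2 | alternative 1 | (2-methyl-1,3-dioxolan-2-yl)acetaldehyde | O=CCC1(C)OCCO1
A3 | alternative 1 | trans-2,3-disubstituted 3-methylcyclopentanone aldol | O=C1CC[C@](C)(CC2OCCO2)[C@H]1[C@@H](O)CC3(C)OCCO3
A4 | alternative 2 | 5-isopropyl-2-methyl-5-(triethylsilyloxy)cyclopent-1-ene-1-carbaldehyde | CC(C)[C@]1(O[Si](CC)(CC)CC)CCC(C)=C1C=O
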